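**Plan**

- Labels: skeleton atoms are numbered along the target SMILES (ester atoms left out): C1–C2 ethyl, C3=C4, C5, spiro C6, C7H2–O8, C9, C10, C11, C12=C13, C14, C15, C16, C17 (CO2Me), C18, quaternary C19, C20, N21, C22 (N-methyl), C23. Ring A = C12–C16, ring B = C13/C14/C17–C19, ring C = cycloheptene, ring D = piperidine, ring E = dihydropyran.
- Cuts, in retrosynthetic order: O8–C3 (cyclodehydration), N21–C20 (reductive amination), then C6–C19 by an Ireland–Claisen ring contraction of a spiro seven-membered lactone. The enabling feature is that the C6–C19 bond between the two quaternary carbons of rings B/C/D lies gamma,delta to C7 (a former carboxyl carbon) and allylic to the ring A/C alkene C12=C13.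
- The lactone is cut at C10–C11 (ring-closing metathesis), O–C7 (acylation) and C11–C12 (vinyl addition). This leaves a diquinane enone (cuts C13=C19 aldol, C17–C18 alkylation, C14–C17 Michael) and a pentenoic acid that carries C9.
- Forward order of rings: A (bought as cyclopentenone), B (aldol condensation), lactone (esterification, metathesis, hydrogenation), C (ring contraction), D (reductive amination), E (cyclodehydration).
- Stereochemistry: C14 from a catalytic asymmetric Michael addition; C9 from an iridium-catalysed asymmetric allylic alkylation; C12 from convex-face vinyl addition, relayed in the sigmatropic step to C19 (suprafacial) and C6 (ring-locked ketene acetal, boat); C17 from kinetic protonation after that step.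

Key step: step 16

Remark: from step 4 to step 15 C17, and from step 12 to step 15 C6, are carried as mixtures of epimers. Both carbons are trigonal in the ketene acetals of step 16 and are set there, so the SMILES leave them undefined until then.
Remark: in steps 1 and 9 the catalyst antipode is the one that delivers the stated product configuration; the antipode written is the expected one.

**Route**

Step 1
Reactants: 1 cyclopent-2-en-1-one; 2 dimethyl malonate
Product: 3 dimethyl 2-[(1S)-3-oxocyclopentyl]propanedioate
Conditions: LiAl[(S)-BINOLate]2 (lithium aluminium bis[(S)-1,1'-binaphthalene-2,2'-diolate], 5 mol%), KOtBu (4.5 mol%), 4 Å molecular sieves, THF, rt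
Reagents that add atoms: none
Why: Catalytic asymmetric Michael addition of a malonate to a cyclic enone under heterobimetallic Lewis acid/Brønsted base catalysis is well established, and the catalyst selects the enone face and so sets C14 (S).

Step 2
Reactants: 3 dimethyl 2-[(1S)-3-oxocyclopentyl]propanedioate; 4 3-bromo-1,1-dimethoxypropan-2-one
Product: 5 dimethyl 2-(3,3-dimethoxy-2-oxopropyl)-2-[(1S)-3-oxocyclopentyl]propanedioate
Conditions: NaH, THF/DMF, 0 °C; then 4, 0 °C → rt
Reagents that add atoms: none
Why: Malonic ester alkylation: the malonate C–H is far more acidic than the ketone alpha hydrogens, so only its anion forms and displaces bromide from the activated alpha-bromo ketone (SN2), leaving C14 untouched.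

Step 3
Reactants: 5 dimethyl 2-(3,3-dimethoxy-2-oxopropyl)-2-[(1S)-3-oxocyclopentyl]propanedioate
Product: 7 dimethyl (3aS)-6-(dimethoxymethyl)-1-oxo-1,2,3,3a,4,5-hexahydropentalene-4,4-dicarboxylate, via aldol adduct 6 (not isolated)
Conditions: pyrrolidine (0.3 equiv), AcOH (0.3 equiv), toluene, 70 °C
Reagents that add atoms: none
Why: Intramolecular aldol condensation of the 1,6-diketone: the C13 enamine attacks the acetal-activated C19 ketone (5-exo-trig, ring B) and dehydration into conjugation with C12=O should give the tetrasubstituted enone, whereas the competing C18-to-C12 aldol gives a bridged ketol that cannot dehydrate and reverts.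

Step 4
Reactants: 7 dimethyl (3aS)-6-(dimethoxymethyl)-1-oxo-1,2,3,3a,4,5-hexahydropentalene-4,4-dicarboxylate
Product: 8 methyl (3aR)-6-(dimethoxymethyl)-1-oxo-1,2,3,3a,4,5-hexahydropentalene-4-carboxylate (C17 epimers)
Conditions: LiCl, H2O, DMSO, 140 °C
Reagents that add atoms: none
Why: Krapcho dealkoxycarbonylation (chloride attack at the O-methyl group, loss of CO2, protonation of the ester enolate) runs under neutral conditions that spare acetal and enone; the C17 epimer mixture is acceptable because C17 is set in step 16.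

Step 5
Reactants: 8 methyl (3aR)-6-(dimethoxymethyl)-1-oxo-1,2,3,3a,4,5-hexahydropentalene-4-carboxylate (C17 epimers)
Product: 9 methyl (1S,3aR)-6-(dimethoxymethyl)-1-ethenyl-1-hydroxy-1,2,3,3a,4,5-hexahydropentalene-4-carboxylate (C12 hydroxyl on the face opposite C14–H; C17 epimers)
Conditions: CH2=CHMgBr, CeCl3, THF, −78 °C; aq NH4Cl; chromatography on base-washed silica
Reagents that add atoms: vinylmagnesium bromide, C=C[Mg]Br
Why: Organocerium 1,2-addition suppresses enolisation, and conjugate addition is blocked at the fully substituted C19; the reagent should approach C12 from the convex face, anti to the ring B bond C14–C17, so that the oxygen ends on the face opposite C14–H, and the minor C12 epimer would be removed here.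

Step 6
Reactants: 10 tert-butyl methyl(2-oxoethyl)carbamate; 11 methyl 2-(triphenyl-λ5-phosphanylidene)acetate
Product: 12 methyl (2E)-4-[(tert-butoxycarbonyl)(methyl)amino]but-2-enoate
Conditions: CH2Cl2, rt
Reagents that add atoms: none
Why: Wittig olefination with a stabilised ylide should give the E enoate.

Step 7
Reactants: 12 methyl (2E)-4-[(tert-butoxycarbonyl)(methyl)amino]but-2-enoate
Product: 13 tert-butyl [(2E)-4-hydroxybut-2-en-1-yl](methyl)carbamate
Conditions: iBu2AlH (2.2 equiv), CH2Cl2, −78 °C; aq potassium sodium tartrate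
Reagents that add atoms: none
Why: Aluminium hydride 1,2-reduction of an enoate to the allylic alcohol at low temperature leaves the N,N-disubstituted carbamate and the alkene geometry intact.

Step 8
Reactants: 13 tert-butyl [(2E)-4-hydroxybut-2-en-1-yl](methyl)carbamate
Product: 14 tert-butyl {(2E)-4-[(methoxycarbonyl)oxy]but-2-en-1-yl}(methyl)carbamate
Conditions: ClCO2Me, pyridine, CH2Cl2, 0 °C
Reagents that add atoms: methyl chloroformate, COC(=O)Cl
Why: Acylation of a primary allylic alcohol to its methyl carbonate gives the leaving group needed for allylic substitution.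

Step 9
Reactants: 14 tert-butyl {(2E)-4-[(methoxycarbonyl)oxy]but-2-en-1-yl}(methyl)carbamate; 2 dimethyl malonate
Product: 15 dimethyl 2-[(2S)-1-[(tert-butoxycarbonyl)(methyl)amino]but-3-en-2-yl]propanedioate
Conditions: [Ir(cod)Cl]2 (2 mol%), (Ra,R,R)-O,O'-(1,1'-binaphthalene-2,2'-diyl) N,N-bis(1-phenylethyl)phosphoramidite (4 mol%), 1,5,7-triazabicyclo[4.4.0]dec-5-ene (8 mol%), THF, rt, no added base
Reagents that add atoms: none
Why: Iridium-catalysed asymmetric allylic alkylation of a linear E carbonate gives the branched product; the methoxide released from the carbonate deprotonates the malonate and the ligand controls the new vinyl-bearing centre C9 (S).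

Step 10
Reactants: 15 dimethyl 2-[(2S)-1-[(tert-butoxycarbonyl)(methyl)amino]but-3-en-2-yl]propanedioate; 16 pent-1-en-3-one
Product: 17 dimethyl 2-[(2S)-1-[(tert-butoxycarbonyl)(methyl)amino]but-3-en-2-yl]-2-(3-oxopentyl)propanedioate
Conditions: DBU (10 mol%), MeCN, rt
Reagents that add atoms: none
Why: Base-catalysed Michael addition of the remaining malonate C–H to a vinyl ketone installs C5–C1 of the side chain at the ketone oxidation level without touching C9.

Step 11
Reactants: 17 dimethyl 2-[(2S)-1-[(tert-butoxycarbonyl)(methyl)amino]but-3-en-2-yl]-2-(3-oxopentyl)propanedioate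
Product: 18 dimethyl 2-[(2S)-1-[(tert-butoxycarbonyl)(methyl)amino]but-3-en-2-yl]-2-[2-(2-ethyl-1,3-dioxolan-2-yl)ethyl]propanedioate
Conditions: HOCH2CH2OH, pyridinium p-toluenesulfonate (cat.), benzene, reflux (Dean–Stark)
Reagents that add atoms: ethylene glycol, OCCO
Why: Ketalisation under weakly acidic conditions that spare the Boc group masks the ketone against the strong bases and the borane used later.

Step 12
Reactants: 18 dimethyl 2-[(2S)-1-[(tert-butoxycarbonyl)(methyl)amino]but-3-en-2-yl]-2-[2-(2-ethyl-1,3-dioxolan-2-yl)ethyl]propanedioate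
Product: 20 (3S)-3-{[(tert-butoxycarbonyl)(methyl)amino]methyl}-2-[2-(2-ethyl-1,3-dioxolan-2-yl)ethyl]pent-4-enoic acid (C6 epimers), via malonic diacid 19 (not isolated)
Conditions: KOH, MeOH/H2O, 70 °C; 1 M HCl to pH 3, 0 °C; Cu2O (cat.), MeCN, 80 °C
Reagents that add atoms: potassium hydroxide, [K+].[OH-]
Why: Saponification and decarboxylation of a dialkylmalonate (malonic ester synthesis) tolerate carbamate and ketal; the C6 epimer mixture is irrelevant because C6 becomes trigonal in step 16.

Step 13
Reactants: 9 methyl (1S,3aR)-6-(dimethoxymethyl)-1-ethenyl-1-hydroxy-1,2,3,3a,4,5-hexahydropentalene-4-carboxylate; 20 (3S)-3-{[(tert-butoxycarbonyl)(methyl)amino]methyl}-2-[2-(2-ethyl-1,3-dioxolan-2-yl)ethyl]pent-4-enoic acid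
Product: 22 diene ester of alcohol 9 acylated by acid 20 (C6 and C17 epimers), via acid chloride 21 (not isolated)
Conditions: 20, 1-chloro-N,N,2-trimethylprop-1-en-1-amine, CH2Cl2, 0 °C; 9, KN(SiMe3)2, THF, −78 °C; then 21, −78 → −20 °C
Reagents that add atoms: none
Why: O-acylation of a pre-formed tertiary alkoxide by an acid chloride made under neutral conditions is the standard way to hindered tertiary allylic esters (direct attack and the ketene pathway converge on the same ester), and the low temperature prevents a premature enolate rearrangement.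

Step 14
Reactants: 22 diene ester of alcohol 9 acylated by acid 20
Product: 23 unsaturated spiro seven-membered lactone with the C10=C11 ring alkene (C6 and C17 epimers)
Conditions: second-generation Grubbs catalyst RuCl2(=CHPh)(PCy3)(H2IMes) (10 mol%), CH2Cl2 (2 mM), 40 °C
Reagents that add atoms: none
Why: Ring-closing metathesis of the two vinyl groups forms the seven-membered lactone (C10=C11); full substitution at C12 favours the reactive ester conformer and the tetrasubstituted C13=C19 alkene is inert to the catalyst.

Step 15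
Reactants: 23 unsaturated spiro seven-membered lactone
Product: 24 saturated spiro seven-membered lactone (C12–O on the face opposite C14–H; C9 S; C6 and C17 epimers)
Conditions: H2 (4 atm), RhCl(PPh3)3 (10 mol%), benzene/EtOH, rt
Reagents that add atoms: none
Why: Homogeneous hydrogenation reduces the cis-disubstituted ring alkene only, without hydrogenolysis of the tertiary allylic C–O bond and without touching the tetrasubstituted alkene, which removes the second allylic system before the rearrangement.

Step 16
Reactants: 24 saturated spiro seven-membered lactone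
Product: 27 tricyclic carboxylic acid with quaternary C6 and C19 (C7 carboxyl; C17 ester cis to C6), via bis(silyl ketene acetal) 25 (not isolated), via rearranged silyl ester 26 (not isolated)
Conditions: LiN(iPr)2 (3 equiv), Me3SiCl/Et3N, THF, −78 °C; toluene, 100 °C; AcOH/NaOAc buffer, THF/H2O, 0 °C
Reagents that add atoms: none
Why: Both ester alpha positions (C6 of the lactone and C17) are deprotonated and silylated, and on heating the cyclic ketene acetal undergoes a concerted suprafacial [3,3] shift (Ireland–Claisen; closest precedent: ring contraction of alkenyl lactone silyl ketene acetals to cycloalkene carboxylic acids) in which C6–C19 forms, C12–O breaks and the alkene moves to C12=C13. Ring C closes pericyclically through this one bond: the C9–C10–C11 chain spans positions 1 and 4 of the six-atom array, so only a boat transition state is possible and the seven-membered lactone contracts to the cycloheptene. C19 is set by transfer of chirality from C12, the new bond arising on the face from which the oxygen leaves (the face opposite C14–H); C6 is set by the ring-fixed ketene acetal geometry (ring oxygen and C9 cis) together with the enforced boat, which places the carboxyl over the diquinane and the ketal chain outward. The step needs the [3,3] shift to outrun silyl migration and elimination and to use the C13=C19 alkene only, which the lactone tether secures by holding C6 over C19 (no other allylic system remains once C10–C11 is saturated); with C17 trigonal the attacked face of ring B is also less encumbered. Buffered hydrolysis then frees the C7 acid and protonates the C17 ketene acetal from the convex face (the side of C14–H, away from the new C6 substituents), which should give the C17 ester cis to C6 as in the target.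

Step 17
Reactants: 27 tricyclic carboxylic acid
Product: 28 tricyclic primary alcohol (C7 hydroxymethyl)
Conditions: BH3·SMe2, THF, 0 °C → rt; MeOH
Reagents that add atoms: none
Why: Borane reduces a carboxylic acid much faster than a methyl ester or carbamate, and the shielded tetrasubstituted alkene should survive at this temperature.

Step 18
Reactants: 28 tricyclic primary alcohol
Product: 31 tetracyclic amino hydroxy ketone (ring D closed), via amino aldehyde 29 (not isolated), via iminium ion 30 (not isolated)
Conditions: CF3CO2H/H2O (9:1), CH2Cl2, 0 °C → rt; evaporate; NaBH(OAc)3, NaOAc, ClCH2CH2Cl, rt; aq NaHCO3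
Reagents that add atoms: water, O
Why: Aqueous acid removes the Boc group and hydrolyses both acetals, and the secondary amine then condenses with the C20 aldehyde (free or as its lactol with C7–OH) to the six-membered iminium ion, which triacetoxyborohydride reduces while leaving the ketone and ester alone (intramolecular reductive amination); no stereocentre is created because C9 and C19 are already fixed.

Step 19
Reactants: 31 tetracyclic amino hydroxy ketone
Product: 33 CNP0159589.3, via cyclic hemiketal 32 (not isolated)
Conditions: (1S)-camphor-10-sulfonic acid (1.3 equiv), 4 Å molecular sieves, toluene, 90 °C; aq NaHCO3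
Reagents that add atoms: none
Why: Acid-catalysed cyclodehydration of a delta-hydroxy ketone through its hemiketal and oxocarbenium ion gives the 6-alkyl-3,4-dihydro-2H-pyran, the endocyclic enol ether being favoured over the exocyclic ethylidene isomer; more than one equivalent of acid is needed because the amine is protonated first.

**Compound list**

1 | cyclopent-2-en-1-one | O=C1C=CCC1 | starting material
2 | dimethyl malonate | COC(=O)CC(=O)OC | starting material
3 | dimethyl 2-[(1S)-3-oxocyclopentyl]propanedioate | COC(=O)C(C(=O)OC)[C@H]1CCC(=O)C1 | intermediate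
4 | 3-bromo-1,1-dimethoxypropan-2-one | COC(OC)C(=O)CBr | starting material
5 | dimethyl 2-(3,3-dimethoxy-2-oxopropyl)-2-[(1S)-3-oxocyclopentyl]propanedioate | COC(=O)C(CC(=O)C(OC)OC)(C(=O)OC)[C@H]1CCC(=O)C1 | intermediate
6 | aldol adduct (bicyclic beta-hydroxy ketone, C13–C19 bond formed) | O=C1CC[C@H]2C1C(O)(C(OC)OC)CC2(C(=O)OC)C(=O)OC | intermediate (not isolated)
7 | dimethyl (3aS)-6-(dimethoxymethyl)-1-oxo-1,2,3,3a,4,5-hexahydropentalene-4,4-dicarboxylate | O=C1CC[C@H]2C1=C(C(OC)OC)CC2(C(=O)OC)C(=O)OC | intermediate
8 | methyl (3aR)-6-(dimethoxymethyl)-1-oxo-1,2,3,3a,4,5-hexahydropentalene-4-carboxylate (C17 epimers) | O=C1CC[C@H]2C1=C(C(OC)OC)CC2C(=O)OC | intermediate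
9 | methyl (1S,3aR)-6-(dimethoxymethyl)-1-ethenyl-1-hydroxy-1,2,3,3a,4,5-hexahydropentalene-4-carboxylate (C12 hydroxyl on the face opposite C14–H; C17 epimers) | O[C@]1(C=C)CC[C@@H]2C(C(=O)OC)CC(C(OC)OC)=C12 | intermediate
10 | tert-butyl methyl(2-oxoethyl)carbamate | CN(CC=O)C(=O)OC(C)(C)C | starting material
11 | methyl 2-(triphenyl-λ5-phosphanylidene)acetate | COC(=O)C=P(c1ccccc1)(c1ccccc1)c1ccccc1 | starting material
12 | methyl (2E)-4-[(tert-butoxycarbonyl)(methyl)amino]but-2-enoate | COC(=O)/C=C/CN(C)C(=O)OC(C)(C)C | intermediate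
13 | tert-butyl [(2E)-4-hydroxybut-2-en-1-yl](methyl)carbamate | OC/C=C/CN(C)C(=O)OC(C)(C)C | intermediate
14 | tert-butyl {(2E)-4-[(methoxycarbonyl)oxy]but-2-en-1-yl}(methyl)carbamate | COC(=O)OC/C=C/CN(C)C(=O)OC(C)(C)C | intermediate
15 | dimethyl 2-[(2S)-1-[(tert-butoxycarbonyl)(methyl)amino]but-3-en-2-yl]propanedioate | C=C[C@H](CN(C)C(=O)OC(C)(C)C)C(C(=O)OC)C(=O)OC | intermediate
16 | pent-1-en-3-one | C=CC(=O)CC | starting material
17 | dimethyl 2-[(2S)-1-[(tert-butoxycarbonyl)(methyl)amino]but-3-en-2-yl]-2-(3-oxopentyl)propanedioate | C=C[C@H](CN(C)C(=O)OC(C)(C)C)C(CCC(=O)CC)(C(=O)OC)C(=O)OC | intermediate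
18 | dimethyl 2-[(2S)-1-[(tert-butoxycarbonyl)(methyl)amino]but-3-en-2-yl]-2-[2-(2-ethyl-1,3-dioxolan-2-yl)ethyl]propanedioate | C=C[C@H](CN(C)C(=O)OC(C)(C)C)C(CCC1(CC)OCCO1)(C(=O)OC)C(=O)OC | intermediate
19 | malonic diacid of 18 | C=C[C@H](CN(C)C(=O)OC(C)(C)C)C(CCC1(CC)OCCO1)(C(=O)O)C(=O)O | intermediate (not isolated)
20 | (3S)-3-{[(tert-butoxycarbonyl)(methyl)amino]methyl}-2-[2-(2-ethyl-1,3-dioxolan-2-yl)ethyl]pent-4-enoic acid (C6 epimers) | C=C[C@H](CN(C)C(=O)OC(C)(C)C)C(CCC1(CC)OCCO1)C(=O)O | intermediate
21 | acid chloride of 20 | C=C[C@H](CN(C)C(=O)OC(C)(C)C)C(CCC1(CC)OCCO1)C(=O)Cl | intermediate (not isolated)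
22 | diene ester of alcohol 9 acylated by acid 20 (C6 and C17 epimers) | C=C[C@H](CN(C)C(=O)OC(C)(C)C)C(CCC1(CC)OCCO1)C(=O)O[C@]2(C=C)CC[C@@H]3C(C(=O)OC)CC(C(OC)OC)=C23 | intermediate
23 | unsaturated spiro seven-membered lactone, C10=C11 ring alkene (C6 and C17 epimers) | O=C1O[C@]2(C=C[C@H](CN(C)C(=O)OC(C)(C)C)C1CCC4(CC)OCCO4)CC[C@@H]3C(C(=O)OC)CC(C(OC)OC)=C23 | intermediate
24 | saturated spiro seven-membered lactone (C12–O on the face opposite C14–H; C9 S; C6 and C17 epimers) | O=C1O[C@]2(CC[C@H](CN(C)C(=O)OC(C)(C)C)C1CCC4(CC)OCCO4)CC[C@@H]3C(C(=O)OC)CC(C(OC)OC)=C23 | intermediate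
25 | bis(silyl ketene acetal) of 24 (lactone C6=C7 and C17) | C[Si](C)(C)OC1=C(CCC4(CC)OCCO4)[C@@H](CN(C)C(=O)OC(C)(C)C)CC[C@@]2(O1)CC[C@@H]3C(=C(OC)O[Si](C)(C)C)CC(C(OC)OC)=C23 | intermediate (not isolated)
26 | rearranged silyl ester (C7 trimethylsilyl ester, C17 ketene acetal) | CCC5(OCCO5)CC[C@@]2(C(=O)O[Si](C)(C)C)[C@@H](CN(C)C(=O)OC(C)(C)C)CCC3=C4[C@H](CC3)C(=C(OC)O[Si](C)(C)C)C[C@@]42C(OC)OC | intermediate (not isolated)
27 | tricyclic carboxylic acid (rings A/B/C; quaternary C6 and C19; C7 carboxyl; C20 dimethyl acetal; C17 ester cis to C6) | CCC5(OCCO5)CC[C@@]2(C(=O)O)[C@@H](CN(C)C(=O)OC(C)(C)C)CCC3=C4[C@H](CC3)[C@H](C(=O)OC)C[C@@]42C(OC)OC | intermediate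
28 | tricyclic primary alcohol (C7 hydroxymethyl) | CCC5(OCCO5)CC[C@@]2(CO)[C@@H](CN(C)C(=O)OC(C)(C)C)CCC3=C4[C@H](CC3)[C@H](C(=O)OC)C[C@@]42C(OC)OC | intermediate
29 | amino aldehyde (C23 methylamine, C20 aldehyde, C3 ketone, C7 hydroxyl) | CCC(=O)CC[C@@]2(CO)[C@@H](CNC)CCC3=C4[C@H](CC3)[C@H](C(=O)OC)C[C@@]42C=O | intermediate (not isolated)
30 | iminium ion (C20=N21, ring D) | CCC(=O)CC[C@@]2(CO)[C@@H]1CCC3=C4[C@H](CC3)[C@H](C(=O)OC)C[C@@]42C=[N+](C)C1 | intermediate (not isolated)
31 | tetracyclic amino hydroxy ketone (rings A–D; C7 hydroxymethyl; 3-oxopentyl chain on C6) | CCC(=O)CC[C@@]2(CO)[C@@H]1CCC3=C4[C@H](CC3)[C@H](C(=O)OC)C[C@@]42CN(C)C1 | intermediate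
32 | cyclic hemiketal of 31 (O8–C3 bond formed) | CCC1(O)CC[C@@]2(CO1)[C@@H]1CCC3=C4[C@H](CC3)[C@H](C(=O)OC)C[C@@]42CN(C)C1 | intermediate (not isolated)
33 | CNP0159589.3 | CCC1=CC[C@@]2(CO1)[C@@H]1CCC3=C4[C@H](CC3)[C@H](C(=O)OC)C[C@@]42CN(C)C1 | target

**Step count**

Total: 19 steps. Longest linear sequence: 14 steps (steps 6–12, then 13–19, from 10).

**Steps most likely to fail**

Step 16. The bond between two carbons that both become quaternary may form more slowly than the ketene acetal is lost to silyl migration or elimination of the tertiary allylic carboxylate. The fallback makes only C19 quaternary in the sigmatropic step and quaternises C6 afterwards by a Michael addition at the aldehyde level; it sets out from 15 and 9.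
- Saponification and decarboxylation of 15 (as in step 12) give (3R)-3-{[(tert-butoxycarbonyl)(methyl)amino]methyl}pent-4-enoic acid F1.
- Coupling with 9 (DCC, DMAP) gives the diene ester F2, ring-closing metathesis the unsaturated lactone F3, and hydrogenation over RhCl(PPh3)3 the alpha-unsubstituted spiro lactone F4.
- Ring contraction under the conditions of step 16 now joins a secondary ketene acetal carbon to C19 and gives the C6–H acid F5.
- BH3·SMe2 gives the alcohol F6 and Dess–Martin periodinane the aldehyde F7.
- Pyrrolidine-catalysed Michael addition to 16, expected from the outer face of the enamine, gives the keto aldehyde F8.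
- NaBH4 at −78 °C should reduce only the aldehyde to the hydroxy ketone F9, which loses the Boc group and acetal under the acid of step 18 to give 29 and so returns to the route at 31.

Step 13. The hindered tertiary alkoxide may be acylated more slowly than it decomposes, or the acid chloride may be consumed through its ketene. The fallback joins the fragments through carbon first and closes the ester bond intramolecularly; it sets out from 9 and 20.
- Cross-metathesis (second-generation Hoveyda–Grubbs catalyst RuCl2(=CH-C6H4-2-OiPr)(H2IMes)) gives the (E)-hydroxy acid F10.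
- Hydrogenation over RhCl(PPh3)3 gives the seco hydroxy acid F11.
- Lactonisation with 2-methyl-6-nitrobenzoic anhydride and DMAP at high dilution closes the seven-membered ring and returns to the route at 24.

Step 18. With C7–OH free, lactol and hemiketal equilibria may slow iminium formation enough that hydride reduces a carbonyl or oxocarbenium carbon instead. The fallback runs the ring closure stepwise with the hydroxyl blocked; it sets out from 28.
- Ac2O/pyridine gives the C7 acetate F12.
- The acid treatment and NaBH(OAc)3 of step 18 then give the amino keto acetate F13 with no hydroxyl–carbonyl equilibria in play.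
- K2CO3/MeOH at 0 °C removes the acetate and returns to the route at 31.

**Further compounds**

F1 | step 16 | (3R)-3-{[(tert-butoxycarbonyl)(methyl)amino]methyl}pent-4-enoic acid | C=C[C@H](CN(C)C(=O)OC(C)(C)C)CC(=O)O
F2 | step 16 | diene ester of alcohol 9 acylated by F1 | C=C[C@H](CN(C)C(=O)OC(C)(C)C)CC(=O)O[C@]2(C=C)CC[C@@H]3C(C(=O)OC)CC(C(OC)OC)=C23
F3 | step 16 | unsaturated spiro lactone without the C6 side chain | O=C1O[C@]2(C=C[C@H](CN(C)C(=O)OC(C)(C)C)C1)CC[C@@H]3C(C(=O)OC)CC(C(OC)OC)=C23
F4 | step 16 | alpha-unsubstituted saturated spiro lactone | O=C1O[C@]2(CC[C@H](CN(C)C(=O)OC(C)(C)C)C1)CC[C@@H]3C(C(=O)OC)CC(C(OC)OC)=C23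
F5 | step 16 | tricyclic C6–H carboxylic acid | OC(=O)[C@@H]2[C@@H](CN(C)C(=O)OC(C)(C)C)CCC3=C4[C@H](CC3)[C@H](C(=O)OC)C[C@@]42C(OC)OC
F6 | step 16 | tricyclic C6–H primary alcohol | OC[C@@H]2[C@@H](CN(C)C(=O)OC(C)(C)C)CCC3=C4[C@H](CC3)[C@H](C(=O)OC)C[C@@]42C(OC)OC
F7 | step 16 | tricyclic C6–H aldehyde | O=C[C@@H]2[C@@H](CN(C)C(=O)OC(C)(C)C)CCC3=C4[C@H](CC3)[C@H](C(=O)OC)C[C@@]42C(OC)OC
F8 | step 16 | keto aldehyde with quaternary C6 | CCC(=O)CC[C@@]2(C=O)[C@@H](CN(C)C(=O)OC(C)(C)C)CCC3=C4[C@H](CC3)[C@H](C(=O)OC)C[C@@]42C(OC)OC
F9 | step 16 | N-Boc hydroxy ketone with C20 dimethyl acetal | CCC(=O)CC[C@@]2(CO)[C@@H](CN(C)C(=O)OC(C)(C)C)CCC3=C4[C@H](CC3)[C@H](C(=O)OC)C[C@@]42C(OC)OC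
F10 | step 13 | (E)-hydroxy acid from cross-metathesis of 9 and 20 | OC(=O)C(CCC1(CC)OCCO1)[C@@H](CN(C)C(=O)OC(C)(C)C)/C=C/[C@@]2(O)CC[C@@H]3C(C(=O)OC)CC(C(OC)OC)=C23
F11 | step 13 | saturated seco hydroxy acid | OC(=O)C(CCC1(CC)OCCO1)[C@@H](CN(C)C(=O)OC(C)(C)C)CC[C@@]2(O)CC[C@@H]3C(C(=O)OC)CC(C(OC)OC)=C23
F12 | step 18 | C7 acetate of 28 | CCC5(OCCO5)CC[C@@]2(COC(C)=O)[C@@H](CN(C)C(=O)OC(C)(C)C)CCC3=C4[C@H](CC3)[C@H](C(=O)OC)C[C@@]42C(OC)OC
F13 | step 18 | tetracyclic amino keto acetate | CCC(=O)CC[C@@]2(COC(C)=O)[C@@H]1CCC3=C4[C@H](CC3)[C@H](C(=O)OC)C[C@@]42CN(C)C1
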